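Labels: the chroman has benzo ring A and pyran ring C (O1, C2, C3, C4, C4a, C8a). Ring B is the 4-hydroxyphenyl on C2, ring D the resorcinol ring on C4, ring E the catechol ring of the stilbene.
Retrosynthetic cuts, in order: seven O–benzyl bonds; the ring D–vinyl bond (Heck); C2–ring B (arylation of a C2 oxocarbenium ion); C3–C4 together with O1–C2 (formal [4+2]); C4–ring D (Grignard addition).
Enabling feature: C4 is a diarylmethine on C4a, ortho to the O1-bearing C8a of ring A. O1=C8a–C4a=C4 can therefore be unmasked as an ortho-quinone methide, and the oxygen on C3 lets C2–C3 arrive as the enamine of an α-alkoxyacetaldehyde.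
Forward order: rings D and A are joined at C4, the carbinol is exchanged for a sulfone, and ring C closes in the annulation. Ring B is then placed on C2, ring E is attached through the alkene, and all benzyl groups fall last.
Stereochemistry: C3 and C4 (3R,4R, trans) come from an (S)-diphenylprolinol silyl ether catalyst. C2 (2R, cis to O3, trans to ring D) comes from substrate control in the oxocarbenium arylation, and the E alkene from the Heck reaction.

Key step: step 5

Assumption: slow rotation about the C4–ring D bond is treated as a conformational matter, not as an extra stereogenic element.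

Step 1
Reactants: 1 5-bromoresorcinol
Product: 2 1,3-bis(benzyloxy)-5-bromobenzene
Conditions: BnBr, K2CO3, DMF, 25 → 60 °C
Reagents that add atoms: benzyl bromide, BrCc1ccccc1
Why: Williamson ether synthesis, in which both phenolates are alkylated by the primary benzylic bromide while the aryl bromide is inert to carbonate.

Step 2
Reactants: 2 1,3-bis(benzyloxy)-5-bromobenzene
Product: 3 1,5-bis(benzyloxy)-3-bromo-2-iodobenzene
Conditions: NIS, MeCN, 0 → 25 °C, dark
Reagents that add atoms: N-iodosuccinimide, O=C1CCC(=O)N1I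
Why: Electrophilic aromatic iodination, which in 5-substituted resorcinol diethers avoids the site between the two ethers and enters the position ortho to one ether and para to the other, here next to bromine.

Step 3
Reactants: 3 1,5-bis(benzyloxy)-3-bromo-2-iodobenzene; 4 4-(benzyloxy)-2-hydroxybenzaldehyde
Product: 7 racemic 5-(benzyloxy)-2-{[2-bromo-4,6-bis(benzyloxy)phenyl](hydroxy)methyl}phenol, via aryl Grignard reagent 5 (not isolated), via chloromagnesium phenolate 6 (not isolated)
Conditions: 3, i-PrMgCl·LiCl, THF, −30 °C; 4, i-PrMgCl, THF, −78 °C; combine, −30 → 0 °C; aq NH4Cl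
Reagents that add atoms: none
Why: Iodine–magnesium exchange followed by Grignard 1,2-addition, where iodine exchanges far faster than bromine, the ortho-bromoarylmagnesium species holds below 0 °C, prior deprotonation of 4 spares the aryl reagent, and the racemic carbinol centre is harmless because step 5 makes it planar.

Step 4
Reactants: 7 racemic 5-(benzyloxy)-2-{[2-bromo-4,6-bis(benzyloxy)phenyl](hydroxy)methyl}phenol
Product: 8 racemic 5-(benzyloxy)-2-{[2-bromo-4,6-bis(benzyloxy)phenyl](4-methylbenzenesulfonyl)methyl}phenol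
Conditions: p-TolSO2H, CH2Cl2, 25 °C
Reagents that add atoms: p-toluenesulfinic acid, Cc1ccc(cc1)S(=O)O
Why: SN1-type substitution of a benzhydrol, in which the mild acidity of the sulfinic acid ionises the doubly donor-stabilised carbinol and the soft sulfur end of the sulfinate captures the cation to give the thermodynamically preferred, storable sulfone.

Step 5
Reactants: 8 racemic 5-(benzyloxy)-2-{[2-bromo-4,6-bis(benzyloxy)phenyl](4-methylbenzenesulfonyl)methyl}phenol; 9 benzyloxyacetaldehyde
Product: 13 (3R,4R)-3,7-bis(benzyloxy)-4-[2-bromo-4,6-bis(benzyloxy)phenyl]chroman-2-ol (3,4-trans; both C2 anomers), via ortho-quinone methide 10 (not isolated), via enamine 11 (not isolated), via phenol aldehyde 12 (not isolated)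
Conditions: (S)-2-[diphenyl(trimethylsilyloxy)methyl]pyrrolidine (20 mol %), 9 (3 equiv), solid NaHCO3 (2 equiv), CH2Cl2, 0 → 25 °C
Reagents that add atoms: none
Why: Solid NaHCO3 deprotonates the phenol of 8 and the phenolate expels p-toluenesulfinate, so both enantiomers of 8 converge on the planar quinone methide 10, while the amine condenses with 9 to the (E)-enamine 11; C3 of 11 attacks C4 of 10 (C3–C4 bond, ring A rearomatises) and the water liberated in enamine formation hydrolyses the iminium or N,O-aminal to phenol aldehyde 12 and frees the catalyst. The closest known reaction type is the diarylprolinol silyl ether catalysed Michael addition–hemiacetalisation of enolisable aldehydes with ortho-quinone methides released by base from 2-(1-sulfonylalkyl)phenols, and α-alkoxyacetaldehydes are proven donors in the related syn-selective enamine Michael addition to nitroalkenes. Ring C closes by 6-exo-trig addition of O1 to the aldehyde carbon C2 of 12 (O1–C2 bond), so that overall the O1=C8a–C4a=C4 heterodiene and the C2=C3 enamine bond combine in a formal [4+2] sense. C3 is controlled by the catalyst, whose CPh2(OSiMe3) arm covers one face of the s-trans enamine so that C4 bonds to the open face (3R); C4 is controlled by the compact synclinal approach in which the enamine nitrogen sits over the carbonyl end of (E)-10, the syn Michael topology that becomes the 3,4-trans relationship in the ring (4R); C2 is left as an anomeric mixture because it is made planar again in step 7. The step needs conjugate attack at C4 in preference to quinone methide dimerisation, sulfinate return and self-aldolisation of 9, which the aromatisation-driven electrophilicity of C4, the slow heterogeneous release of 10 and an excess of 9 should secure.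

Step 6
Reactants: 13 (3R,4R)-3,7-bis(benzyloxy)-4-[2-bromo-4,6-bis(benzyloxy)phenyl]chroman-2-ol
Product: 14 (3R,4R)-3,7-bis(benzyloxy)-4-[2-bromo-4,6-bis(benzyloxy)phenyl]chroman-2-yl acetate (both C2 anomers)
Conditions: Ac2O, pyridine, DMAP (cat.), CH2Cl2, 0 → 25 °C
Reagents that add atoms: acetic anhydride, CC(=O)OC(C)=O
Why: DMAP-catalysed O-acylation of the lactol hydroxyl, which gives the anomeric acetate because the ring-closed tautomer dominates, and which leaves C3 and C4 untouched.

Step 7
Reactants: 14 (3R,4R)-3,7-bis(benzyloxy)-4-[2-bromo-4,6-bis(benzyloxy)phenyl]chroman-2-yl acetate; 15 1-(benzyloxy)-4-bromobenzene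
Product: 18 (2R,3R,4R)-3,7-bis(benzyloxy)-2-[4-(benzyloxy)phenyl]-4-[2-bromo-4,6-bis(benzyloxy)phenyl]chromane (2,3-cis-3,4-trans), via arylzinc chloride 16 (not isolated), via C2 oxocarbenium ion 17 (not isolated)
Conditions: 15, Mg, LiCl, ZnCl2, THF, 25 °C; then 14, BF3·OEt2, CH2Cl2, −78 → −30 °C
Reagents that add atoms: none
Why: Lewis-acid-promoted C-arylation of an anomeric acetate by an organozinc reagent (the C-glycosylation manifold), in which BF3·OEt2 ionises 14 to 17 and the aryl group enters pseudoaxially on the half-chair that keeps the C3 ether and ring D pseudoequatorial, that is on the face opposite ring D, which sets 2R, whereas the other face would need a 1,3-diaxial encounter with ring D.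

Step 8
Reactants: 19 3,4-bis(benzyloxy)benzaldehyde
Product: 20 3,4-bis(benzyloxy)styrene
Conditions: Ph3PCH3Br, KOt-Bu, THF, 0 → 25 °C
Reagents that add atoms: methyltriphenylphosphonium bromide, C[P+](c1ccccc1)(c1ccccc1)c1ccccc1.[Br-]
Why: Wittig methylenation of a non-enolisable aromatic aldehyde by the unstabilised ylide, with no other electrophilic site in 19.

Step 9
Reactants: 18 (2R,3R,4R)-3,7-bis(benzyloxy)-2-[4-(benzyloxy)phenyl]-4-[2-bromo-4,6-bis(benzyloxy)phenyl]chromane; 20 3,4-bis(benzyloxy)styrene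
Product: 21 (2R,3R,4R)-3,7-bis(benzyloxy)-2-[4-(benzyloxy)phenyl]-4-{2,4-bis(benzyloxy)-6-[(E)-2-(3,4-bis(benzyloxy)phenyl)ethenyl]phenyl}chromane
Conditions: Pd2(dba)3 (5 mol %), [HP(t-Bu)3]BF4, Cy2NMe, 1,4-dioxane, 90 °C
Reagents that add atoms: none
Why: Mizoroki–Heck reaction, in which the bulky electron-rich phosphine lets zerovalent palladium insert into the hindered C–Br bond (both ethers are meta to it), syn-insertion at the terminal carbon of 20 and syn β-hydride elimination give the E-stilbene, and an amine base without carboxylate disfavours C–H palladation of ring A.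

Step 10
Reactants: 21 (2R,3R,4R)-3,7-bis(benzyloxy)-2-[4-(benzyloxy)phenyl]-4-{2,4-bis(benzyloxy)-6-[(E)-2-(3,4-bis(benzyloxy)phenyl)ethenyl]phenyl}chromane
Product: 22 (2R,3R,4R)-4-{2-[(E)-2-(3,4-dihydroxyphenyl)ethenyl]-4,6-dihydroxyphenyl}-2-(4-hydroxyphenyl)chromane-3,7-diol (CNP0170061.2)
Conditions: BCl3 (1 M in CH2Cl2), C6HMe5, CH2Cl2, −78 → −30 °C; MeOH quench
Reagents that add atoms: none
Why: Lewis-acid ether cleavage with a cation scavenger, in which BCl3 activates each benzyl ether and pentamethylbenzene takes up the benzyl cation by Friedel–Crafts benzylation, so the alkene that hydrogenolysis would saturate survives, while the low temperature and the missing 5-oxygen on ring A should keep the C4–ring D and C2–O1 bonds and all three stereocentres intact.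

Compound list
1 | 5-bromoresorcinol | Oc1cc(O)cc(Br)c1 | starting material
2 | 1,3-bis(benzyloxy)-5-bromobenzene | Brc1cc(OCc2ccccc2)cc(OCc2ccccc2)c1 | intermediate
3 | 1,5-bis(benzyloxy)-3-bromo-2-iodobenzene | Ic1c(Br)cc(OCc2ccccc2)cc1OCc1ccccc1 | intermediate
4 | 4-(benzyloxy)-2-hydroxybenzaldehyde | O=Cc1ccc(OCc2ccccc2)cc1O | starting material
5 | [2-bromo-4,6-bis(benzyloxy)phenyl]magnesium chloride (in situ) | Cl[Mg]c1c(Br)cc(OCc2ccccc2)cc1OCc1ccccc1 | intermediate
6 | chloromagnesium 5-(benzyloxy)-2-formylphenolate (in situ) | O=Cc1ccc(OCc2ccccc2)cc1O[Mg]Cl | intermediate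
7 | racemic 5-(benzyloxy)-2-{[2-bromo-4,6-bis(benzyloxy)phenyl](hydroxy)methyl}phenol | Oc1cc(OCc2ccccc2)ccc1C(O)c1c(OCc2ccccc2)cc(OCc2ccccc2)cc1Br | intermediate
8 | racemic 5-(benzyloxy)-2-{[2-bromo-4,6-bis(benzyloxy)phenyl](4-methylbenzenesulfonyl)methyl}phenol | Oc1cc(OCc2ccccc2)ccc1C(c1c(OCc2ccccc2)cc(OCc2ccccc2)cc1Br)S(=O)(=O)c1ccc(C)cc1 | intermediate
9 | benzyloxyacetaldehyde | O=CCOCc1ccccc1 | starting material
10 | (6E)-3-(benzyloxy)-6-{[2-bromo-4,6-bis(benzyloxy)phenyl]methylidene}cyclohexa-2,4-dien-1-one (in situ) | O=C1C=C(OCc2ccccc2)C=C/C1=C\c1c(OCc2ccccc2)cc(OCc2ccccc2)cc1Br | intermediate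
11 | (S)-1-[(E)-2-(benzyloxy)ethenyl]-2-[diphenyl(trimethylsilyloxy)methyl]pyrrolidine (in situ) | c1ccccc1CO/C=C/N1CCC[C@H]1C(c1ccccc1)(c1ccccc1)O[Si](C)(C)C | intermediate
12 | (2R,3R)-2-(benzyloxy)-3-[4-(benzyloxy)-2-hydroxyphenyl]-3-[2-bromo-4,6-bis(benzyloxy)phenyl]propanal (in situ) | O=C[C@H](OCc1ccccc1)[C@H](c1ccc(OCc2ccccc2)cc1O)c1c(OCc2ccccc2)cc(OCc2ccccc2)cc1Br | intermediate
13 | (3R,4R)-3,7-bis(benzyloxy)-4-[2-bromo-4,6-bis(benzyloxy)phenyl]chroman-2-ol, 3,4-trans, both C2 anomers | OC1Oc2cc(OCc3ccccc3)ccc2[C@H](c2c(OCc3ccccc3)cc(OCc3ccccc3)cc2Br)[C@H]1OCc1ccccc1 | intermediate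
14 | (3R,4R)-3,7-bis(benzyloxy)-4-[2-bromo-4,6-bis(benzyloxy)phenyl]chroman-2-yl acetate, both C2 anomers | CC(=O)OC1Oc2cc(OCc3ccccc3)ccc2[C@H](c2c(OCc3ccccc3)cc(OCc3ccccc3)cc2Br)[C@H]1OCc1ccccc1 | intermediate
15 | 1-(benzyloxy)-4-bromobenzene | Brc1ccc(OCc2ccccc2)cc1 | starting material
16 | [4-(benzyloxy)phenyl]zinc chloride (in situ) | Cl[Zn]c1ccc(OCc2ccccc2)cc1 | intermediate
17 | (3R,4R)-3,7-bis(benzyloxy)-4-[2-bromo-4,6-bis(benzyloxy)phenyl]-3,4-dihydrochromenylium ion (in situ) | C1=[O+]c2cc(OCc3ccccc3)ccc2[C@H](c2c(OCc3ccccc3)cc(OCc3ccccc3)cc2Br)[C@H]1OCc1ccccc1 | intermediate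
18 | (2R,3R,4R)-3,7-bis(benzyloxy)-2-[4-(benzyloxy)phenyl]-4-[2-bromo-4,6-bis(benzyloxy)phenyl]chromane | C(Oc1ccc([C@H]2Oc3cc(OCc4ccccc4)ccc3[C@H](c3c(OCc4ccccc4)cc(OCc4ccccc4)cc3Br)[C@H]2OCc2ccccc2)cc1)c1ccccc1 | intermediate
19 | 3,4-bis(benzyloxy)benzaldehyde | O=Cc1ccc(OCc2ccccc2)c(OCc2ccccc2)c1 | starting material
20 | 3,4-bis(benzyloxy)styrene | C=Cc1ccc(OCc2ccccc2)c(OCc2ccccc2)c1 | intermediate
21 | (2R,3R,4R)-3,7-bis(benzyloxy)-2-[4-(benzyloxy)phenyl]-4-{2,4-bis(benzyloxy)-6-[(E)-2-(3,4-bis(benzyloxy)phenyl)ethenyl]phenyl}chromane | C(Oc1ccc([C@H]2Oc3cc(OCc4ccccc4)ccc3[C@H](c3c(OCc4ccccc4)cc(OCc4ccccc4)cc3/C=C/c3ccc(OCc4ccccc4)c(OCc4ccccc4)c3)[C@H]2OCc2ccccc2)cc1)c1ccccc1 | intermediate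
22 | (2R,3R,4R)-4-{2-[(E)-2-(3,4-dihydroxyphenyl)ethenyl]-4,6-dihydroxyphenyl}-2-(4-hydroxyphenyl)chromane-3,7-diol | Oc1ccc([C@H]2Oc3cc(O)ccc3[C@H](c3c(O)cc(O)cc3/C=C/c3ccc(O)c(O)c3)[C@H]2O)cc1 | target

Total step count: 10. Longest linear sequence: 9 steps (1, 2, 3, 4, 5, 6, 7, 9, 10) from 5-bromoresorcinol.

Steps most likely to fail

Step 5.
- Risk: Ring D carries two ortho substituents and is twisted out of the quinone methide plane, so it partly covers both faces of C4. Carbon–carbon bond formation may then become slow enough for quinone methide dimerisation, sulfinate return and self-aldolisation of 9 to compete. Reaction through the minor quinone methide geometry would erode the trans selectivity.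
- Fallback (from 8, back at 13): the catalytic enamine is replaced by a stoichiometric, auxiliary-bound glycolate enolate at the acid oxidation level.
- (4S)-4-benzyl-3-[(benzyloxy)acetyl]-1,3-oxazolidin-2-one F1 is made from (S)-4-benzyl-1,3-oxazolidin-2-one (n-BuLi) and benzyloxyacetyl chloride. It is enolised with TiCl4 and i-Pr2NEt in CH2Cl2 at −78 °C, and 8 is added.
- Amine and Lewis acid release the same quinone methide 10. The much more nucleophilic chelated enolate adds to C4 on the face left open by the benzyl group of the auxiliary (3R) and gives the imide adduct (4S)-4-benzyl-3-{(2R,3R)-2-(benzyloxy)-3-[4-(benzyloxy)-2-hydroxyphenyl]-3-[2-bromo-4,6-bis(benzyloxy)phenyl]propanoyl}-1,3-oxazolidin-2-one F2.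
- Et3N with catalytic DMAP lets O1 attack the imide carbonyl and expel the auxiliary. This gives the lactone (3R,4R)-3,7-bis(benzyloxy)-4-[2-bromo-4,6-bis(benzyloxy)phenyl]chroman-2-one F3, at which stage any C4 epimer is removed.
- i-Bu2AlH in toluene at −78 °C reduces F3 to lactol 13.

Step 7.
- Risk: The aryl-oxygen-stabilised cation is short-lived. Loss of the C3 proton to an enol ether may outrun arylation, and the facial bias exerted by ring D may prove insufficient.
- Fallback (from 13, back at 18): the ring is opened and reclosed with inversion instead of being substituted at C2.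
- Bromide 15 is lithiated (n-BuLi, THF, −78 °C) and transmetalated with ClTi(Oi-Pr)3 to [4-(benzyloxy)phenyl]tri(propan-2-olato)titanium F4.
- An excess of F4 adds under non-chelation control to the aldehyde tautomer 12 of the lactol. This gives the 1,2-anti diol monoether (1S,2R,3R)-2-(benzyloxy)-1-[4-(benzyloxy)phenyl]-3-[4-(benzyloxy)-2-hydroxyphenyl]-3-[2-bromo-4,6-bis(benzyloxy)phenyl]propan-1-ol F5.
- An intramolecular Mitsunobu etherification (PPh3, DIAD, THF, 0 °C) displaces the benzylic alcohol by O1 with inversion (6-exo-tet) and delivers the 2R flavan 18.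

Step 10.
- Risk: Seven ethers must fall, one of them a secondary alkyl ether that needs warmer conditions. In that window, Lewis-acid ionisation of the C2–O1 bond (epimerisation at C2) and cationic attack on the very electron-rich stilbene may set in.
- Fallback (from 18, back at 22): the benzyl groups are removed before the alkene exists, and the last step becomes a mild ester cleavage.
- BCl3 and C6HMe5 convert 18 to (2R,3R,4R)-4-(2-bromo-4,6-dihydroxyphenyl)-2-(4-hydroxyphenyl)chromane-3,7-diol F6.
- Ac2O in pyridine gives its pentaacetate F7.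
- A Heck coupling of F7 with commercial 3,4-diacetoxystyrene under the conditions of step 9 gives the heptaacetate of the target F8.
- Catalytic NaOMe in degassed MeOH at 0 °C, neutralised with acidic resin, releases 22.

Further compounds
F1 | step 5 | (4S)-4-benzyl-3-[(benzyloxy)acetyl]-1,3-oxazolidin-2-one | O=C(COCc1ccccc1)N1[C@@H](Cc2ccccc2)COC1=O
F2 | step 5 | (4S)-4-benzyl-3-{(2R,3R)-2-(benzyloxy)-3-[4-(benzyloxy)-2-hydroxyphenyl]-3-[2-bromo-4,6-bis(benzyloxy)phenyl]propanoyl}-1,3-oxazolidin-2-one | O=C([C@H](OCc1ccccc1)[C@H](c1ccc(OCc2ccccc2)cc1O)c1c(OCc2ccccc2)cc(OCc2ccccc2)cc1Br)N1[C@@H](Cc2ccccc2)COC1=O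
F3 | step 5 | (3R,4R)-3,7-bis(benzyloxy)-4-[2-bromo-4,6-bis(benzyloxy)phenyl]chroman-2-one | O=C1Oc2cc(OCc3ccccc3)ccc2[C@H](c2c(OCc3ccccc3)cc(OCc3ccccc3)cc2Br)[C@H]1OCc1ccccc1
F4 | step 7 | [4-(benzyloxy)phenyl]tri(propan-2-olato)titanium | CC(C)O[Ti](OC(C)C)(OC(C)C)c1ccc(OCc2ccccc2)cc1
F5 | step 7 | (1S,2R,3R)-2-(benzyloxy)-1-[4-(benzyloxy)phenyl]-3-[4-(benzyloxy)-2-hydroxyphenyl]-3-[2-bromo-4,6-bis(benzyloxy)phenyl]propan-1-ol | C(Oc1ccc(cc1)[C@H](O)[C@H](OCc1ccccc1)[C@H](c1ccc(OCc2ccccc2)cc1O)c1c(OCc2ccccc2)cc(OCc2ccccc2)cc1Br)c1ccccc1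
F6 | step 10 | (2R,3R,4R)-4-(2-bromo-4,6-dihydroxyphenyl)-2-(4-hydroxyphenyl)chromane-3,7-diol | Oc1ccc([C@H]2Oc3cc(O)ccc3[C@H](c3c(O)cc(O)cc3Br)[C@H]2O)cc1
F7 | step 10 | (2R,3R,4R)-3,7-diacetoxy-2-(4-acetoxyphenyl)-4-(2,4-diacetoxy-6-bromophenyl)chromane | CC(=O)Oc1ccc([C@H]2Oc3cc(OC(C)=O)ccc3[C@H](c3c(OC(C)=O)cc(OC(C)=O)cc3Br)[C@H]2OC(C)=O)cc1
F8 | step 10 | (2R,3R,4R)-3,7-diacetoxy-2-(4-acetoxyphenyl)-4-{2,4-diacetoxy-6-[(E)-2-(3,4-diacetoxyphenyl)ethenyl]phenyl}chromane | CC(=O)Oc1ccc([C@H]2Oc3cc(OC(C)=O)ccc3[C@H](c3c(OC(C)=O)cc(OC(C)=O)cc3/C=C/c3ccc(OC(C)=O)c(OC(C)=O)c3)[C@H]2OC(C)=O)cc1
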